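**Plan**

- Retrosynthetic cuts, in order: the O7–acyl ester bond; the side-chain C1′=C2′ olefin (enal back to propenyl, cross-metathesis); C6–C7 (crossed benzoin, opens the carbocycle); C8a–C8 and C8–C7 (carbonylative coupling of a pyranyl triflate, CO and a 1-ethoxyvinyl unit); C4a=C5 (two-carbon homologation of the ring carbonyl of kojic acid).
- Enabling feature: C7 carries OH and CH3 between the C6 and C8 ketones of the carbocycle C4a–C5–C6–C7–C8–C8a, so C6–C7 is the bond an aldehyde-derived acyl anion at C6 forms with the methyl ketone of a pyruvoyl group (C8–C7) on C8a. C4a=C5 is exocyclic to the pyran ring (O2, C1, C8a, C4a, C4, C3), so a 4-(formylmethylene)-4H-pyran already has the unsaturation of the isochromene-6,8-dione.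
- Forward: the pyran ring is that of kojic acid; C5–C6 are added at the ring carbonyl and C8–C7 at the former enol carbon; the carbocycle closes as the second ring in the benzoin step; esterification, exchange of the propenyl terminus for the enal and desilylation follow.
- An (E)-propenyl group stands in for the enal until the ring is closed, because a free enal would compete for the carbene and an enal acetal would not survive the acid that unmasks the diketone.
- Stereochemistry: the single stereocentre C7 (R) is set by the chiral triazolylidene in the benzoin step and, being quaternary, cannot epimerise later; the side-chain (E)-olefin comes from E-selective olefination and then cross-metathesis.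

Key step: step 7

Remark on geometry: the exocyclic C4=CH–CHO bond of the pyran-4-ylidene acetaldehydes is a push–pull bond of low rotational barrier; they are written as the (Z) isomer (formyl on the C3 side), the one that can close, and should equilibrate with the (E) isomer.

Remark on the catalyst: the (5aS,10bR) aminoindanol-derived triazolium salt is assumed to direct attack to the Re face of the C7 ketone; if a scouting run shows the opposite sense, its commercial enantiomer is used.

**Route**

Step 1
Reactants: 1 kojic acid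
Product: 2 6-(hydroxymethyl)-4-oxo-4H-pyran-3-yl trifluoromethanesulfonate
Conditions: PhNTf2 (1.05 equiv), Et3N, MeCN, 0 °C → rt
Reagents that add atoms: N-phenylbis(trifluoromethanesulfonimide), O=S(=O)(N(c1ccccc1)S(=O)(=O)C(F)(F)F)C(F)(F)F
Why: Chemoselective O-triflation: only the acidic enolic 5-OH is deprotonated by the amine and sulfonylated by the mild triflimide, the primary alcohol being left alone.

Step 2
Reactants: 2 6-(hydroxymethyl)-4-oxo-4H-pyran-3-yl trifluoromethanesulfonate
Product: 3 6-formyl-4-oxo-4H-pyran-3-yl trifluoromethanesulfonate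
Conditions: Dess–Martin periodinane, CH2Cl2, 0 °C → rt
Reagents that add atoms: none
Why: Dess–Martin oxidation of the primary allylic-type alcohol should stop at the aldehyde under neutral conditions that the enol triflate and the pyranone tolerate.

Step 3
Reactants: 3 6-formyl-4-oxo-4H-pyran-3-yl trifluoromethanesulfonate
Product: 4 4-oxo-6-[(1E)-prop-1-en-1-yl]-4H-pyran-3-yl trifluoromethanesulfonate
Conditions: CH3CHI2, CrCl2, THF, 0 °C → rt
Reagents that add atoms: 1,1-diiodoethane, CC(I)I
Why: Takai–Utimoto ethylidenation: the gem-dichromium reagent should add only to the aldehyde (pyranone carbonyl and triflate inert) and eliminate to the (E)-olefin.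

Step 4
Reactants: 4 4-oxo-6-[(1E)-prop-1-en-1-yl]-4H-pyran-3-yl trifluoromethanesulfonate; 5 (Z)-1-bromo-2-ethoxyethene
Product: 8 (4Z)-4-(2-oxoethylidene)-6-[(1E)-prop-1-en-1-yl]-4H-pyran-3-yl trifluoromethanesulfonate, via (Z)-2-ethoxyvinyllithium 6 (not isolated), via tertiary pyran-4-ol adduct 7 (not isolated)
Conditions: 5, t-BuLi (2 equiv), Et2O, −78 °C; then 4, THF, −78 °C; then 1 M aq. HCl, 0 °C
Reagents that add atoms: water, O (the new aldehyde oxygen; the carbinol oxygen leaves as water)
Why: Two-carbon formyl-olefination of a ketone with 2-ethoxyvinyllithium: 1,2-addition to the doubly vinylogous ester carbonyl at −78 °C should outrun attack at the triflate, and on acidification the bis-allylic carbinol ionises to a 4-(2-ethoxyvinyl)pyrylium ion that takes up water at the alkoxy-bearing carbon and loses ethanol to leave the push–pull enal.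

Step 5
Reactants: 8 (4Z)-4-(2-oxoethylidene)-6-[(1E)-prop-1-en-1-yl]-4H-pyran-3-yl trifluoromethanesulfonate; 9 tributyl(1-ethoxyvinyl)stannane
Product: 10 (2Z)-2-{3-(2-ethoxyprop-2-enoyl)-6-[(1E)-prop-1-en-1-yl]-4H-pyran-4-ylidene}acetaldehyde
Conditions: CO (1 atm), Pd(PPh3)4 (5 mol %), LiCl (3 equiv), THF, 55 °C
Reagents that add atoms: carbon monoxide, [C-]#[O+]
Why: Carbonylative Stille coupling: oxidative addition of the enol triflate, CO insertion ahead of the slow transmetalation of the α-alkoxyvinylstannane and reductive elimination should give the α-ethoxy enone, a masked 1,2-diketone, with the aldehyde and the olefins untouched.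

Step 6
Reactants: 10 (2Z)-2-{3-(2-ethoxyprop-2-enoyl)-6-[(1E)-prop-1-en-1-yl]-4H-pyran-4-ylidene}acetaldehyde
Product: 11 (2Z)-2-{3-(2-oxopropanoyl)-6-[(1E)-prop-1-en-1-yl]-4H-pyran-4-ylidene}acetaldehyde
Conditions: 1 M aq. HCl, THF, 0 °C → rt
Reagents that add atoms: water, O
Why: Acid hydrolysis of the enol ether (C-protonation, addition of water, loss of ethanol) should free the methyl ketone of the pyruvoyl group, the molecule holding no acid-labile protecting group and the push–pull aldehyde only protonating reversibly on oxygen.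

Step 7
Reactants: 11 (2Z)-2-{3-(2-oxopropanoyl)-6-[(1E)-prop-1-en-1-yl]-4H-pyran-4-ylidene}acetaldehyde
Product: 12 (7R)-7-hydroxy-7-methyl-3-[(1E)-prop-1-en-1-yl]-6H-isochromene-6,8(7H)-dione
Conditions: (5aS,10bR)-2-(pentafluorophenyl)-5a,10b-dihydro-4H,6H-indeno[2,1-b][1,2,4]triazolo[4,3-d][1,4]oxazin-2-ium tetrafluoroborate (20 mol %), i-Pr2NEt (20 mol %), 4 Å MS, toluene, 25 → 40 °C
Reagents that add atoms: none
Why: Proposed new method: the triazolylidene should add to the C6 aldehyde, proton transfer gives the Breslow enaminol, this acyl anion equivalent attacks the C7 ketone of the pyruvoyl group, and proton transfer with loss of the carbene leaves the C6 ketone and the C7 tertiary alcohol. The closest known reaction type is the enantioselective intramolecular crossed aldehyde–ketone benzoin reaction under chiral bicyclic triazolium catalysis, which gives six-membered tertiary α-ketols; untested here are a push–pull (vinylogous formate) aldehyde as acyl anion source and a 1,2-diketone as acceptor. The carbocycle C4a–C5–C6–C7–C8–C8a closes in the 6-exo-trig mode, the (Z) geometry at C4a=C5 that it needs being supplied by rotation about this low-barrier push–pull bond. C7 is set under catalyst control: the aminoindanol backbone shields one face of the Breslow intermediate and the hydrogen bond from its enol O–H to the ketone oxygen orders the transition state, so that the Re face of the C7 carbonyl (O > C8 > CH3) is attacked, which corresponds to (R). Site selectivity for C7 over C8 rests on the higher electrophilicity of the acetyl-type ketone (C8 is a vinylogous ester conjugated with O2–C1=C8a and would close a five-membered ring), and acyl-anion reactivity should prevail over homoenolate reactivity because the β-carbon C4a is fully substituted and its protonation would break the conjugation of the pyran ring. The aprotic, alcohol-free medium and the weak amine base should keep the reversible carbene adducts at the ketones and at C1 from going on to acyl transfer or ring opening.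

Step 8
Reactants: 13 orsellinic acid
Product: 14 tert-butyldimethylsilyl 2,4-bis[(tert-butyldimethylsilyl)oxy]-6-methylbenzoate
Conditions: TBSCl (3.5 equiv), imidazole, DMF, rt
Reagents that add atoms: tert-butyldimethylsilyl chloride, CC(C)(C)[Si](C)(C)Cl
Why: Exhaustive O-silylation (two aryl silyl ethers and the silyl ester) under imidazole catalysis at room temperature should avoid the decarboxylation to which the free acid is prone.

Step 9
Reactants: 14 tert-butyldimethylsilyl 2,4-bis[(tert-butyldimethylsilyl)oxy]-6-methylbenzoate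
Product: 15 2,4-bis[(tert-butyldimethylsilyl)oxy]-6-methylbenzoyl chloride
Conditions: (COCl)2, DMF (cat.), CH2Cl2, 0 °C → rt; used crude
Reagents that add atoms: oxalyl chloride, O=C(Cl)C(=O)Cl
Why: Vilsmeier-type activation converts a silyl ester directly into the acid chloride without releasing HCl, so the aryl silyl ethers should survive.

Step 10
Reactants: 12 (7R)-7-hydroxy-7-methyl-3-[(1E)-prop-1-en-1-yl]-6H-isochromene-6,8(7H)-dione; 15 2,4-bis[(tert-butyldimethylsilyl)oxy]-6-methylbenzoyl chloride
Product: 16 (7R)-7-methyl-6,8-dioxo-3-[(1E)-prop-1-en-1-yl]-7,8-dihydro-6H-isochromen-7-yl 2,4-bis[(tert-butyldimethylsilyl)oxy]-6-methylbenzoate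
Conditions: LiHMDS (1.05 equiv), THF, −78 °C; then 15, −78 → 0 °C
Reagents that add atoms: none
Why: O-acylation of a tertiary lithium alkoxide by a donor-substituted 2,6-disubstituted aroyl chloride (addition–elimination with acylium character) should succeed where amine-catalysed acylation is too slow, and it leaves the configuration at C7 untouched.

Step 11
Reactants: 16 (7R)-7-methyl-6,8-dioxo-3-[(1E)-prop-1-en-1-yl]-7,8-dihydro-6H-isochromen-7-yl 2,4-bis[(tert-butyldimethylsilyl)oxy]-6-methylbenzoate; 17 (E)-crotonaldehyde
Product: 18 (7R)-7-methyl-6,8-dioxo-3-[(1E)-3-oxoprop-1-en-1-yl]-7,8-dihydro-6H-isochromen-7-yl 2,4-bis[(tert-butyldimethylsilyl)oxy]-6-methylbenzoate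
Conditions: Hoveyda–Grubbs II (10 mol %), 17 (10 equiv), CH2Cl2, 40 °C
Reagents that add atoms: none
Why: Olefin cross-metathesis with an enal partner: the ruthenium alkylidene should engage only the 1,2-disubstituted propenyl olefin (the ring olefins are trisubstituted and conjugated) and give the thermodynamically favoured (E)-enal with loss of but-2-ene.

Step 12
Reactants: 18 (7R)-7-methyl-6,8-dioxo-3-[(1E)-3-oxoprop-1-en-1-yl]-7,8-dihydro-6H-isochromen-7-yl 2,4-bis[(tert-butyldimethylsilyl)oxy]-6-methylbenzoate
Product: 19 (7R)-7-methyl-6,8-dioxo-3-[(1E)-3-oxoprop-1-en-1-yl]-7,8-dihydro-6H-isochromen-7-yl 2,4-dihydroxy-6-methylbenzoate (target)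
Conditions: 48% aq. HF, MeCN, 0 °C
Reagents that add atoms: none
Why: Fluoride-driven cleavage of the two aryl silyl ethers under acidic conditions, to which the isochromenedione, the hindered tertiary ester and the enal should be stable.

**Compound list**

1 | kojic acid | O=c1cc(CO)occ1O | starting material
2 | 6-(hydroxymethyl)-4-oxo-4H-pyran-3-yl trifluoromethanesulfonate | OCc1cc(=O)c(OS(=O)(=O)C(F)(F)F)co1 | intermediate
3 | 6-formyl-4-oxo-4H-pyran-3-yl trifluoromethanesulfonate | O=Cc1cc(=O)c(OS(=O)(=O)C(F)(F)F)co1 | intermediate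
4 | 4-oxo-6-[(1E)-prop-1-en-1-yl]-4H-pyran-3-yl trifluoromethanesulfonate | C/C=C/c1cc(=O)c(OS(=O)(=O)C(F)(F)F)co1 | intermediate
5 | (Z)-1-bromo-2-ethoxyethene | CCO/C=C\Br | starting material
6 | (Z)-2-ethoxyvinyllithium (not isolated) | CCO/C=C\[Li] | intermediate
7 | 4-[(Z)-2-ethoxyethenyl]-4-hydroxy-6-[(1E)-prop-1-en-1-yl]-4H-pyran-3-yl trifluoromethanesulfonate (racemic, formed as its lithium alkoxide, not isolated) | CCO/C=C\C1(O)C=C(/C=C/C)OC=C1OS(=O)(=O)C(F)(F)F | intermediate
8 | (4Z)-4-(2-oxoethylidene)-6-[(1E)-prop-1-en-1-yl]-4H-pyran-3-yl trifluoromethanesulfonate | FC(F)(F)S(=O)(=O)OC1=COC(/C=C/C)=C\C1=C\C=O | intermediate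
9 | tributyl(1-ethoxyvinyl)stannane | CCCC[Sn](CCCC)(CCCC)C(=C)OCC | starting material
10 | (2Z)-2-{3-(2-ethoxyprop-2-enoyl)-6-[(1E)-prop-1-en-1-yl]-4H-pyran-4-ylidene}acetaldehyde | C=C(OCC)C(=O)C1=COC(/C=C/C)=C\C1=C\C=O | intermediate
11 | (2Z)-2-{3-(2-oxopropanoyl)-6-[(1E)-prop-1-en-1-yl]-4H-pyran-4-ylidene}acetaldehyde | CC(=O)C(=O)C1=COC(/C=C/C)=C\C1=C\C=O | intermediate
12 | (7R)-7-hydroxy-7-methyl-3-[(1E)-prop-1-en-1-yl]-6H-isochromene-6,8(7H)-dione | O[C@]1(C)C(=O)C=C2C=C(/C=C/C)OC=C2C1=O | intermediate
13 | orsellinic acid | Cc1cc(O)cc(O)c1C(=O)O | starting material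
14 | tert-butyldimethylsilyl 2,4-bis[(tert-butyldimethylsilyl)oxy]-6-methylbenzoate | Cc1cc(O[Si](C)(C)C(C)(C)C)cc(O[Si](C)(C)C(C)(C)C)c1C(=O)O[Si](C)(C)C(C)(C)C | intermediate
15 | 2,4-bis[(tert-butyldimethylsilyl)oxy]-6-methylbenzoyl chloride | Cc1cc(O[Si](C)(C)C(C)(C)C)cc(O[Si](C)(C)C(C)(C)C)c1C(=O)Cl | intermediate
16 | (7R)-7-methyl-6,8-dioxo-3-[(1E)-prop-1-en-1-yl]-7,8-dihydro-6H-isochromen-7-yl 2,4-bis[(tert-butyldimethylsilyl)oxy]-6-methylbenzoate | Cc1cc(O[Si](C)(C)C(C)(C)C)cc(O[Si](C)(C)C(C)(C)C)c1C(=O)O[C@]1(C)C(=O)C=C2C=C(/C=C/C)OC=C2C1=O | intermediate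
17 | (E)-crotonaldehyde | C/C=C/C=O | starting material
18 | (7R)-7-methyl-6,8-dioxo-3-[(1E)-3-oxoprop-1-en-1-yl]-7,8-dihydro-6H-isochromen-7-yl 2,4-bis[(tert-butyldimethylsilyl)oxy]-6-methylbenzoate | Cc1cc(O[Si](C)(C)C(C)(C)C)cc(O[Si](C)(C)C(C)(C)C)c1C(=O)O[C@]1(C)C(=O)C=C2C=C(/C=C/C=O)OC=C2C1=O | intermediate
19 | (7R)-7-methyl-6,8-dioxo-3-[(1E)-3-oxoprop-1-en-1-yl]-7,8-dihydro-6H-isochromen-7-yl 2,4-dihydroxy-6-methylbenzoate | Cc1cc(O)cc(O)c1C(=O)O[C@]1(C)C(=O)C=C2C=C(/C=C/C=O)OC=C2C1=O | target

**Step count and risks**

Total steps: 12. Longest linear sequence: 10 (steps 1–7 and 10–12, from kojic acid).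

Steps most likely to fail:

1. Step 7 (benzoin ring closure). The carbene may fail to turn the electron-rich aldehyde into the Breslow intermediate, may be held as an unproductive adduct at the diketone, or may give poor facial selectivity at C7. The fallback sets out from 11 and comes back at 12. SmI2 in THF at −78 °C should reduce the 1,2-diketone to its samarium enediolate, which closes onto the C6 aldehyde in a pinacol-type reductive aldol to give 6,7-dihydroxy-7-methyl-3-[(1E)-prop-1-en-1-yl]-6,7-dihydro-8H-isochromen-8-one F1. Parikh–Doering oxidation of its secondary allylic C6 alcohol should give racemic 7-hydroxy-7-methyl-3-[(1E)-prop-1-en-1-yl]-6H-isochromene-6,8(7H)-dione F2. Preparative HPLC on a chiral stationary phase then delivers 12.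

2. Step 4 (two-carbon homologation). The vinyllithium may attack the triflate sulfur or add in conjugate fashion, or the pyrylium ion may be hydrated at a ring carbon and open. The fallback sets out from 4 and comes back at 8. Ethynylmagnesium bromide, a milder nucleophile, adds to the ring carbonyl to give 4-ethynyl-4-hydroxy-6-[(1E)-prop-1-en-1-yl]-4H-pyran-3-yl trifluoromethanesulfonate F3. Its acid-catalysed Meyer–Schuster rearrangement (p-TsOH, wet CH2Cl2) gives 8; a Rupe pathway is excluded because both neighbouring carbons are sp2.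

3. Step 11 (cross-metathesis). Initiation at the conjugated, rather electron-poor propenyl olefin may be slow, with catalyst decay and crotonaldehyde self-metathesis taking over. The fallback sets out from 16 and comes back at 18. Allylic oxidation of the terminal methyl group with catalytic SeO2 and t-BuOOH gives (7R)-3-[(1E)-3-hydroxyprop-1-en-1-yl]-7-methyl-6,8-dioxo-7,8-dihydro-6H-isochromen-7-yl 2,4-bis[(tert-butyldimethylsilyl)oxy]-6-methylbenzoate F4. MnO2 then oxidises this allylic alcohol to 18.

**Further compounds**

F1 | step 7 | 6,7-dihydroxy-7-methyl-3-[(1E)-prop-1-en-1-yl]-6,7-dihydro-8H-isochromen-8-one (diastereomer mixture) | OC1C=C2C=C(/C=C/C)OC=C2C(=O)C1(C)O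
F2 | step 7 | racemic 7-hydroxy-7-methyl-3-[(1E)-prop-1-en-1-yl]-6H-isochromene-6,8(7H)-dione | OC1(C)C(=O)C=C2C=C(/C=C/C)OC=C2C1=O
F3 | step 4 | 4-ethynyl-4-hydroxy-6-[(1E)-prop-1-en-1-yl]-4H-pyran-3-yl trifluoromethanesulfonate | C#CC1(O)C=C(/C=C/C)OC=C1OS(=O)(=O)C(F)(F)F
F4 | step 11 | (7R)-3-[(1E)-3-hydroxyprop-1-en-1-yl]-7-methyl-6,8-dioxo-7,8-dihydro-6H-isochromen-7-yl 2,4-bis[(tert-butyldimethylsilyl)oxy]-6-methylbenzoate | Cc1cc(O[Si](C)(C)C(C)(C)C)cc(O[Si](C)(C)C(C)(C)C)c1C(=O)O[C@]1(C)C(=O)C=C2C=C(/C=C/CO)OC=C2C1=O
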